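**Retrosynthetic overview**
1. Target 6 ⇒ benzylic C–N disconnection: the N–H of pyrrolidin-2-one (3) adds to the exocyclic CH2 of p-quinone methide 5.
2. 5 ⇒ tautomer of the fully substituted o-quinone 4 ⇒ two-electron oxidation of tribromo-methylcatechol 2. The methyl C–H is the latent leaving group, so the coupling is a net dehydrogenative C–H/N–H coupling.
3. 2 ⇒ threefold electrophilic bromination of 4-methylcatechol (1).
4. Ring formation: none. The benzene ring and the γ-lactam are both bought intact.

Assumption: the target has no stereocentre (it is achiral), so no stereocontrol is needed; and because the route has only two steps, the risk ranking at the end covers both steps rather than three.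

**Step 1**
Reactants: 1 4-methylbenzene-1,2-diol (4-methylcatechol)
Product: 2 3,4,6-tribromo-5-methylbenzene-1,2-diol
Conditions: Br2 (3.1 equiv), AcOH, 10 °C → rt, 3 h; aq. NaHSO3 quench, precipitate from water
Reagents that add atoms: bromine, BrBr
Why: Electrophilic aromatic bromination (SEAr); each of the three free ring positions is ortho or para to a hydroxyl, so three equivalents of Br2 fill all of them, and the bisulfite quench returns any o-quinone to the catechol; no stereocentre is formed.

**Step 2**
Reactants: 2 3,4,6-tribromo-5-methylbenzene-1,2-diol; 3 pyrrolidin-2-one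
Product: 6 1-(2,3,6-tribromo-4,5-dihydroxybenzyl)pyrrolidin-2-one, via o-quinone 4 (not isolated), via p-quinone methide 5 (not isolated)
Conditions: DDQ (1.0 equiv), 4 Å MS, CH2Cl2, 0 °C, 15 min; then 3 (5 equiv), (PhO)2P(O)OH (10 mol%), 0 → 35 °C, 6 h (red colour fades); aq. Na2S2O4 wash
Reagents that add atoms: none
Why: Proposed new method: a one-flask dehydrogenative benzylic C–H/N–H coupling in which DDQ first oxidises catechol 2 to the persistent, fully substituted o-quinone 4; diphenyl phosphate then acts as a bifunctional proton shuttle (P=O takes a proton from the vinylogous, bromine-acidified methyl while P–OH delivers one to the conjugated carbonyl oxygen) and tautomerises 4 to the 2-hydroxy-p-quinone methide 5; the same acid activates 5 for 1,6-aza-Michael addition of lactam 3 at the unhindered exocyclic CH2, any kinetic O-adduct (lactim ether) re-ionising to 5 and funnelling to the N-benzyl lactam, with rearomatisation to the catechol as driving force; over-reaction should be self-limiting because a second methide from 6 would force the lactam into A(1,3) clash with an ortho bromine and the fully blocked ring cannot self-alkylate; the closest known reaction types are the o-quinone to p-quinone methide isomerisation of 4-alkylcatechol quinones, DDQ-mediated benzylic oxidation of p-alkylphenols and Brønsted-acid-catalysed 1,6-aza-Michael additions to p-quinone methides; no stereocentre is formed.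

**Compound list**
1 | 4-methylbenzene-1,2-diol (4-methylcatechol) | Cc1ccc(O)c(O)c1 | starting material
2 | 3,4,6-tribromo-5-methylbenzene-1,2-diol | Cc1c(Br)c(O)c(O)c(Br)c1Br | intermediate
3 | pyrrolidin-2-one | O=C1CCCN1 | starting material
4 | 3,4,6-tribromo-5-methylcyclohexa-3,5-diene-1,2-dione (o-quinone) | CC1=C(Br)C(=O)C(=O)C(Br)=C1Br | intermediate (not isolated)
5 | 2,3,5-tribromo-6-hydroxy-4-methylidenecyclohexa-2,5-dien-1-one (p-quinone methide) | C=C1C(Br)=C(O)C(=O)C(Br)=C1Br | intermediate (not isolated)
6 | 1-(2,3,6-tribromo-4,5-dihydroxybenzyl)pyrrolidin-2-one | O=C1CCCN1Cc1c(Br)c(O)c(O)c(Br)c1Br | target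

**Total step count:** 2
**Longest linear sequence:** 2 steps (1 → 2 → 6; lactam 3 enters in step 2)

**Steps most likely to fail (both steps of the route, most risky first)**

Step 2 (the proposed new step). The tautomerisation of 4 to 5 may be too slow, so that the quinone persists or the lactam attacks the brominated quinone ring instead. The O-adduct may also fail to funnel to the N-benzyl lactam. The fallback uses known chemistry only; it sets out from 2 and comes back at 6. Catechol 2 is O-methylated twice (MeI, K2CO3, DMF, rt) to give 1,2,4-tribromo-5,6-dimethoxy-3-methylbenzene F1. Its ring is fully substituted, so radical Wohl–Ziegler bromination (NBS, AIBN, PhCF3, 85 °C) can only hit the methyl group and gives 1,2,4-tribromo-3-(bromomethyl)-5,6-dimethoxybenzene F2. The sodium salt of lactam 3 (NaH, THF/DMF, 0 °C → rt) is N-alkylated by this benzylic bromide to give 1-(2,3,6-tribromo-4,5-dimethoxybenzyl)pyrrolidin-2-one F3. Both methyl ethers are then cleaved with BBr3 (4 equiv, CH2Cl2, −78 °C → rt, aqueous work-up) to deliver 6.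

Step 1. The free catechol may be oxidised by bromine, the methyl group may be brominated through a quinone-methide-type pathway, or the third, most hindered bromination may stall. The fallback brominates a redox-inert acetal instead; it sets out from 1 and comes back at 2. Catechol 1 is methylenated (CH2Br2, Cs2CO3, DMF, 100 °C) to 5-methyl-1,3-benzodioxole F4. This is brominated exhaustively under Lewis-acid conditions (Br2 3.3 equiv, Fe powder cat., AcOH/CH2Cl2, rt → 40 °C) to 4,5,7-tribromo-6-methyl-1,3-benzodioxole F5. The acetal is then opened with BBr3 (CH2Cl2, −78 °C → rt, aqueous work-up) to return catechol 2.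

**Further compounds**
F1 | step 2 | 1,2,4-tribromo-5,6-dimethoxy-3-methylbenzene | COc1c(OC)c(Br)c(Br)c(C)c1Br
F2 | step 2 | 1,2,4-tribromo-3-(bromomethyl)-5,6-dimethoxybenzene | COc1c(OC)c(Br)c(Br)c(CBr)c1Br
F3 | step 2 | 1-(2,3,6-tribromo-4,5-dimethoxybenzyl)pyrrolidin-2-one | COc1c(OC)c(Br)c(Br)c(CN2CCCC2=O)c1Br
F4 | step 1 | 5-methyl-1,3-benzodioxole | Cc1ccc2OCOc2c1
F5 | step 1 | 4,5,7-tribromo-6-methyl-1,3-benzodioxole | Cc1c(Br)c2OCOc2c(Br)c1Br
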